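**Plan**

1. Retrosynthesis: the C6 ester C–O bond is cut first. The C4=C5 bond is then traced back, by formal re-insertion of SO2, to a sulfone bridging C4 and C5. That thiacycle is opened at the C5–S bond (C4 thiolate plus C5–C6 epoxide). The C6–C7 bond goes back to the allylzinc of a 3-(bromomethyl)butenolide and a glycolaldehyde ether. The butenolide C7=C11 bond, the C8–vinyl bond and the furanone O–C3 and C1–C2 bonds lead to (R)-citramalic acid and (R)-but-3-yn-2-ol.
2. Forward order of rings: furanone (hydroxy ynone cyclisation), butenolide (ring-closing metathesis), α-methylene lactone with the C6–C7 bond (zinc allylation), thiacycle (eleven-membered along the carbon perimeter, ten-membered through the furanone oxygen), contraction to the ten-membered carbocycle, acylation at C6.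
3. Stereochemistry: C10 comes from (R)-citramalic acid. C8 is set by a catalyst-controlled vinylzinc addition. C7 is set by attack anti to the C8 substituent of the butenolide. C6 is set by the chair transition state of the allylation and then inverted on epoxide formation. The oxirane ester centres come from Sharpless epoxidation of (Z)-2-methylbut-2-en-1-ol.
4. Enabling feature: the C4=C5 alkene lies inside the nine-membered ring O1–C3–C4–C5–C6–C7–C8–C9–C10 defined by the furanone oxygen, which can hold only a cis double bond. C4 is bonded to furanone C3, so in the C4/C5-bridging sulfone its proton is the most acidic and it alone is chlorinated. Sulfur extrusion therefore has to give the Z-alkene.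

Key step: step 17

Remark on numbering: C1 is the furanone ketone carbon, C2 the furanone CH, C3 the furanone enol ether carbon, C4 (with methyl C15) and C5 the alkene carbons, C6 the acyloxy carbon, C7 and C8 the lactone ring carbons (C8 bears O), C9 the methylene, C10 the quaternary furanone carbon (with methyl C14), C11, C12 and C13 the α-carbon, carbonyl and methylidene of the lactone.

Assumption: the zinc allylation of step 10 is taken to follow the chair Zimmerman–Traxler transition state and therefore to give the C6 epimer, which steps 12 and 13 invert. The configurations at C4 (erased in step 17) and at C11 of the selenide-masked intermediates (erased in step 16) are of no consequence and are drawn as the expected isomers.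

**Route**

Step 1
Reactants: 1 (R)-citramalic acid
Product: 2 2-[(4R)-2,2,4-trimethyl-5-oxo-1,3-dioxolan-4-yl]acetic acid
Conditions: 2,2-dimethoxypropane, TsOH·H2O (cat.), CH2Cl2, rt
Reagents that add atoms: 2,2-dimethoxypropane, COC(C)(C)OC
Why: Acid-catalysed acetal exchange ties the α-hydroxy acid into the five-membered dioxolanone and leaves the β-carboxyl free, without touching the stereocentre.

Step 2
Reactants: 2 dioxolanone acid
Product: 4 (3R)-3-hydroxy-3-methyloxolan-2-one, via dioxolanone alcohol 3 (not isolated)
Conditions: BH3·SMe2, THF, 0 °C to rt; MeOH; then TsOH·H2O (cat.), CH2Cl2, rt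
Reagents that add atoms: none
Why: Borane reduces the free carboxylic acid chemoselectively beside the dioxolanone, and acid-catalysed translactonisation of the resulting alcohol expels acetone to give the hydroxy lactone.

Step 3
Reactants: 5 (R)-but-3-yn-2-ol
Product: 6 (R)-tert-butyl(but-3-yn-2-yloxy)dimethylsilane
Conditions: TBSCl, imidazole, CH2Cl2, 0 °C to rt
Reagents that add atoms: tert-butyldimethylsilyl chloride, CC(C)(C)[Si](C)(C)Cl
Why: Standard silylation of a secondary alcohol; the carbinol centre is not involved.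

Step 4
Reactants: 4 hydroxy lactone; 6 silyl ether of (R)-but-3-yn-2-ol
Product: 8 (3R,7R)-7-{[tert-butyl(dimethyl)silyl]oxy}-1,3-dihydroxy-3-methyloct-5-yn-4-one, via lithium acetylide 7 (not isolated)
Conditions: 6, n-BuLi, THF, −78 °C; 4 pre-treated with LiHMDS (1 equiv), THF, −78 °C; −78 to −30 °C; aq. NH4Cl
Reagents that add atoms: none
Why: Addition of a lithium acetylide to a γ-lactone stops at the lithium hemiketal, so work-up should give the hydroxy ynone (in equilibrium with its cyclic hemiketal) with both stereocentres carried in unchanged.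

Step 5
Reactants: 8 dihydroxy ynone
Product: 10 (2R)-5-[(1R)-1-{[tert-butyl(dimethyl)silyl]oxy}ethyl]-2-(2-hydroxyethyl)-2-methylfuran-3(2H)-one, via enaminone 9 (not isolated)
Conditions: Et2NH, EtOH, rt; then AcOH, H2O, THF, rt
Reagents that add atoms: none
Why: Conjugate addition of the amine to the ynone followed by acid-promoted addition–elimination by the tertiary hydroxyl (the classical α'-hydroxy ynone route to 3(2H)-furanones, formally a 5-endo closure) builds the furanone, while the primary hydroxyl could only close a seven-membered ring and stays free.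

Step 6
Reactants: 10 furanone alcohol
Product: 11 2-[(2R)-5-[(1R)-1-{[tert-butyl(dimethyl)silyl]oxy}ethyl]-2-methyl-3-oxo-2,3-dihydrofuran-2-yl]acetaldehyde
Conditions: Dess–Martin periodinane, NaHCO3, CH2Cl2, 0 °C to rt
Reagents that add atoms: none
Why: Buffered Dess–Martin oxidation gives the aldehyde under neutral conditions, which avoids β-elimination of the furanone oxygen.

Step 7
Reactants: 11 furanone aldehyde
Product: 12 (2R)-5-[(1R)-1-{[tert-butyl(dimethyl)silyl]oxy}ethyl]-2-[(2S)-2-hydroxybut-3-en-1-yl]-2-methylfuran-3(2H)-one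
Conditions: divinylzinc (from CH2=CHMgBr and ZnCl2, magnesium salts precipitated with 1,4-dioxane), (+)-MIB [(2R)-3-exo-morpholinoisoborneol] (10 mol %), toluene/Et2O, −20 °C
Reagents that add atoms: divinylzinc, C=C[Zn]C=C
Why: Amino-alcohol-catalysed enantioselective alkenylzinc addition, in which the catalyst and not the remote C10 centre controls the face; the (+)-enantiomer of the ligand is expected to deliver vinyl to the Re face and set C8 as S.

Step 8
Reactants: 12 allylic alcohol; 13 2-(bromomethyl)prop-2-enoic acid
Product: 14 (2S)-1-[(2R)-5-{(1R)-1-[(tert-butyldimethylsilyl)oxy]ethyl}-2-methyl-3-oxo-2,3-dihydrofuran-2-yl]but-3-en-2-yl 2-(bromomethyl)prop-2-enoate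
Conditions: DCC, DMAP (5 mol %), CH2Cl2, 0 °C
Reagents that add atoms: none
Why: Steglich esterification of the secondary alcohol under conditions mild enough to keep the allylic bromide, with retention at C8.

Step 9
Reactants: 14 diene ester
Product: 15 (5S)-3-(bromomethyl)-5-{[(2R)-5-{(1R)-1-[(tert-butyldimethylsilyl)oxy]ethyl}-2-methyl-3-oxo-2,3-dihydrofuran-2-yl]methyl}furan-2(5H)-one
Conditions: second-generation Grubbs catalyst (H2IMes)(PCy3)Cl2Ru=CHPh (5 mol %), toluene, 80 °C
Reagents that add atoms: none
Why: Ring-closing metathesis of an allylic acrylate to a butenolide starts at the monosubstituted vinyl group and closes on the acrylate with loss of ethylene, while the furanone enol ether is inert.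

Step 10
Reactants: 15 bromomethyl butenolide; 16 {[tert-butyl(dimethyl)silyl]oxy}acetaldehyde
Product: 18 (4S,5S)-4-[(1S)-2-{[tert-butyl(dimethyl)silyl]oxy}-1-hydroxyethyl]-5-{[(2R)-5-{(1R)-1-[(tert-butyldimethylsilyl)oxy]ethyl}-2-methyl-3-oxo-2,3-dihydrofuran-2-yl]methyl}-3-methylideneoxolan-2-one, via allylzinc bromide 17 (not isolated)
Conditions: Zn dust, THF/sat. aq. NH4Cl, 0 °C to rt
Reagents that add atoms: none
Why: Barbier allylation with allylic transposition forms C6–C7 and the exocyclic methylene in one operation: the aldehyde attacks C7 anti to the C8 substituent (trans lactone), and the chair Zimmerman–Traxler arrangement of the ring-locked E-allylzinc with the aldehyde substituent equatorial sets C6, epimeric to the target and corrected in step 13.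

Step 11
Reactants: 18 methylene lactone
Product: 19 selenide-masked lactone (18 with H and CH2SePh on C11 in place of the methylidene; CH2SePh trans to the C7 side chain)
Conditions: PhSeH, Et3N (cat.), CH2Cl2, 0 °C
Reagents that add atoms: benzeneselenol, [SeH]c1ccccc1
Why: Conjugate addition of benzeneselenol reversibly masks the α-methylene lactone, which would otherwise capture the thioacetate and thiolate of steps 14 and 15; protonation at C11 is expected to place CH2SePh trans to the C7 substituent.

Step 12
Reactants: 19 selenide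
Product: 20 C6 methanesulfonate of 19
Conditions: MsCl, Et3N, CH2Cl2, −20 °C
Reagents that add atoms: methanesulfonyl chloride, CS(=O)(=O)Cl
Why: Sulfonylation of the only free hydroxyl proceeds with retention and turns C6–O into a leaving group.

Step 13
Reactants: 20 mesylate
Product: 21 epoxy alcohol (C5–C6 oxirane with C6 configured as in the target; free (R)-C4 hydroxyl; selenide-masked lactone)
Conditions: TBAF (3 equiv), THF, 0 °C to rt
Reagents that add atoms: none
Why: Fluoride cleaves both silyl ethers and the liberated primary alkoxide displaces the neighbouring mesylate (intramolecular Williamson reaction, 3-exo-tet) with inversion, which brings C6 to the configuration of the target.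

Step 14
Reactants: 21 epoxy alcohol
Product: 22 C4 thioacetate (S-acetyl at C4 with 4S configuration; C5–C6 oxirane; selenide-masked lactone)
Conditions: PPh3, DIAD, AcSH, THF, 0 °C
Reagents that add atoms: thioacetic acid, CC(=O)S
Why: Mitsunobu thioesterification of the activated, lactate-like secondary alcohol installs sulfur at C4 with inversion, and the epoxide should survive the short exposure at 0 °C.

Step 15
Reactants: 22 thioacetate
Product: 24 macrocyclic hydroxy sulfide (sulfur links C4 and C5; free C6 hydroxyl configured as in the target; CH2SePh on C11), via thiol 23 (not isolated)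
Conditions: K2CO3, degassed MeOH/THF (0.002 M), 0 °C to rt
Reagents that add atoms: none
Why: Methanolysis frees the C4 thiolate, which opens the terminal epoxide at its unhindered carbon C5 in an intramolecular substitution under high dilution; this closes the thiacycle and releases the C6 hydroxyl without touching its configuration.

Step 16
Reactants: 24 macrocyclic sulfide
Product: 26 macrocyclic hydroxy sulfone with free α-methylene lactone (4S; C6, C7, C8 and C10 as in the target), via selenoxide sulfone 25 (not isolated)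
Conditions: mCPBA (3.5 equiv), NaHCO3, CH2Cl2, −20 °C to rt
Reagents that add atoms: 3-chloroperoxybenzoic acid, OOC(=O)c1cccc(Cl)c1
Why: The peracid oxidises the sulfide to the sulfone and the selenide to the selenoxide, whose syn-elimination through the only β-hydrogen (C11–H) regenerates the methylene lactone; the electron-poor alkenes are not epoxidised.

Step 17
Reactants: 26 macrocyclic sulfone
Product: 29 core alcohol (4Z; the target lacking the epoxyangeloyl group), via chloro sulfone 27 (not isolated), via episulfone 28 (not isolated)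
Conditions: LiHMDS (2.1 equiv), THF, −78 °C; C2Cl6; then KOtBu (3 equiv), −78 to 0 °C
Reagents that add atoms: none
Why: This is a Ramberg–Bäcklund reaction in its two-stage form: LiHMDS removes the hydroxyl proton and the C4 proton (the most acidic C–H, flanked by the sulfonyl group and furanone C3), C2Cl6 chlorinates that carbanion to 27, and KOtBu then deprotonates C5, whose carbanion displaces chloride to give episulfone 28, which loses SO2 cheletropically. The transient thiirane dioxide closes 3-exo-tet, and the lasting ten-membered carbocycle (nine-membered through O1) arises by contraction of the thiacycle made in step 15, not by an end-to-end C–C closure. No stereocentre is created, and both C4 epimers of 26 and of 27 converge on the same alkene. The geometry is set by the ring, since the nine-membered ring O1–C3–C4–C5–C6–C7–C8–C9–C10 can hold only the cis (Z) alkene, as in known contractions of medium-ring α-halo sulfones. The step needs chemoselectivity, which stoichiometric base at −78 °C should secure (the sulfone α-protons go before the lactone or furanone is attacked), and the C6 alkoxide cannot be expelled from the adjacent C5 carbanion.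

Step 18
Reactants: 30 angelic acid
Product: 31 (Z)-2-methylbut-2-en-1-ol
Conditions: LiAlH4, Et2O, 0 °C
Reagents that add atoms: none
Why: Hydride reduction of the acid to the allylic alcohol leaves the trisubstituted Z-alkene in place.

Step 19
Reactants: 31 (Z)-2-methylbut-2-en-1-ol
Product: 32 [(2R,3S)-2,3-dimethyloxiran-2-yl]methanol
Conditions: Ti(OiPr)4 (10 mol %), D-(−)-diethyl tartrate (12 mol %), tert-butyl hydroperoxide, 4 Å molecular sieves, CH2Cl2, −20 °C
Reagents that add atoms: tert-butyl hydroperoxide, CC(C)(C)OO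
Why: Katsuki–Sharpless epoxidation, in which the D-(−)-tartrate ligand directs oxygen to the face of the allylic alcohol that gives the (2R,3S) epoxide, with the cis relation of CH2OH and the C3 methyl fixed by the Z-alkene.

Step 20
Reactants: 32 epoxy alcohol
Product: 33 (2S,3S)-2,3-dimethyloxirane-2-carboxylic acid
Conditions: RuCl3·xH2O (2 mol %), NaIO4, CCl4/MeCN/H2O, rt
Reagents that add atoms: water, O
Why: Ruthenium tetroxide generated catalytically oxidises the primary alcohol through the aldehyde hydrate to the acid without opening the oxirane; the C2 descriptor changes from R to S by priority only.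

Step 21
Reactants: 29 core alcohol; 33 (2S,3S)-2,3-dimethyloxirane-2-carboxylic acid
Product: 35 target CNP0258430.4, via mixed anhydride 34 (not isolated)
Conditions: 33, 2,4,6-trichlorobenzoyl chloride, Et3N, THF, rt; then 29, DMAP, toluene, rt
Reagents that add atoms: none
Why: Yamaguchi esterification acylates the hindered allylic C6 hydroxyl with a quaternary acid, with retention at C6 and at both oxirane centres.

**Compound list**

1 | (R)-citramalic acid, (2R)-2-hydroxy-2-methylbutanedioic acid | OC(=O)C[C@@](C)(O)C(=O)O | starting material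
2 | 2-[(4R)-2,2,4-trimethyl-5-oxo-1,3-dioxolan-4-yl]acetic acid | OC(=O)C[C@@]1(C)OC(C)(C)OC1=O | intermediate
3 | (5R)-5-(2-hydroxyethyl)-2,2,5-trimethyl-1,3-dioxolan-4-one (not isolated) | OCC[C@@]1(C)OC(C)(C)OC1=O | intermediate
4 | (3R)-3-hydroxy-3-methyloxolan-2-one | C[C@@]1(O)CCOC1=O | intermediate
5 | (R)-but-3-yn-2-ol | C#C[C@@H](C)O | starting material
6 | (R)-tert-butyl(but-3-yn-2-yloxy)dimethylsilane | C#C[C@@H](C)O[Si](C)(C)C(C)(C)C | intermediate
7 | lithium acetylide of 6 (not isolated) | [Li]C#C[C@@H](C)O[Si](C)(C)C(C)(C)C | intermediate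
8 | (3R,7R)-7-{[tert-butyl(dimethyl)silyl]oxy}-1,3-dihydroxy-3-methyloct-5-yn-4-one | OCC[C@@](C)(O)C(=O)C#C[C@@H](C)O[Si](C)(C)C(C)(C)C | intermediate
9 | (3R,7R,5E)-7-{[tert-butyl(dimethyl)silyl]oxy}-6-(diethylamino)-1,3-dihydroxy-3-methyloct-5-en-4-one (not isolated; E geometry expected) | OCC[C@@](C)(O)C(=O)/C=C(/N(CC)CC)[C@@H](C)O[Si](C)(C)C(C)(C)C | intermediate
10 | (2R)-5-[(1R)-1-{[tert-butyl(dimethyl)silyl]oxy}ethyl]-2-(2-hydroxyethyl)-2-methylfuran-3(2H)-one | OCC[C@@]1(C)OC(=CC1=O)[C@@H](C)O[Si](C)(C)C(C)(C)C | intermediate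
11 | 2-[(2R)-5-[(1R)-1-{[tert-butyl(dimethyl)silyl]oxy}ethyl]-2-methyl-3-oxo-2,3-dihydrofuran-2-yl]acetaldehyde | O=CC[C@@]1(C)OC(=CC1=O)[C@@H](C)O[Si](C)(C)C(C)(C)C | intermediate
12 | (2R)-5-[(1R)-1-{[tert-butyl(dimethyl)silyl]oxy}ethyl]-2-[(2S)-2-hydroxybut-3-en-1-yl]-2-methylfuran-3(2H)-one | C=C[C@@H](O)C[C@@]1(C)OC(=CC1=O)[C@@H](C)O[Si](C)(C)C(C)(C)C | intermediate
13 | 2-(bromomethyl)prop-2-enoic acid | C=C(CBr)C(=O)O | starting material
14 | (2S)-1-[(2R)-5-{(1R)-1-[(tert-butyldimethylsilyl)oxy]ethyl}-2-methyl-3-oxo-2,3-dihydrofuran-2-yl]but-3-en-2-yl 2-(bromomethyl)prop-2-enoate | C=C(CBr)C(=O)O[C@H](C=C)C[C@@]1(C)OC(=CC1=O)[C@@H](C)O[Si](C)(C)C(C)(C)C | intermediate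
15 | (5S)-3-(bromomethyl)-5-{[(2R)-5-{(1R)-1-[(tert-butyldimethylsilyl)oxy]ethyl}-2-methyl-3-oxo-2,3-dihydrofuran-2-yl]methyl}furan-2(5H)-one | BrCC1=C[C@H](C[C@@]2(C)OC(=CC2=O)[C@@H](C)O[Si](C)(C)C(C)(C)C)OC1=O | intermediate
16 | {[tert-butyl(dimethyl)silyl]oxy}acetaldehyde | O=CCO[Si](C)(C)C(C)(C)C | starting material
17 | allylzinc bromide from 15, zinc on the former bromomethyl carbon (not isolated) | Br[Zn]CC1=C[C@H](C[C@@]2(C)OC(=CC2=O)[C@@H](C)O[Si](C)(C)C(C)(C)C)OC1=O | intermediate
18 | (4S,5S)-4-[(1S)-2-{[tert-butyl(dimethyl)silyl]oxy}-1-hydroxyethyl]-5-{[(2R)-5-{(1R)-1-[(tert-butyldimethylsilyl)oxy]ethyl}-2-methyl-3-oxo-2,3-dihydrofuran-2-yl]methyl}-3-methylideneoxolan-2-one (lactone substituents trans; carbinol C6 epimeric to the target) | C=C1C(=O)O[C@@H](C[C@@]2(C)OC(=CC2=O)[C@@H](C)O[Si](C)(C)C(C)(C)C)[C@@H]1[C@H](O)CO[Si](C)(C)C(C)(C)C | intermediate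
19 | selenide-masked lactone: 18 with H and (phenylselanyl)methyl on C11 in place of the methylidene, CH2SePh trans to the C7 side chain | c3ccccc3[Se]C[C@H]1C(=O)O[C@@H](C[C@@]2(C)OC(=CC2=O)[C@@H](C)O[Si](C)(C)C(C)(C)C)[C@@H]1[C@H](O)CO[Si](C)(C)C(C)(C)C | intermediate
20 | C6 methanesulfonate of 19 | c3ccccc3[Se]C[C@H]1C(=O)O[C@@H](C[C@@]2(C)OC(=CC2=O)[C@@H](C)O[Si](C)(C)C(C)(C)C)[C@@H]1[C@H](OS(C)(=O)=O)CO[Si](C)(C)C(C)(C)C | intermediate
21 | epoxy alcohol: C5–C6 oxirane (C6 as in the target), free (R)-C4 hydroxyl, selenide-masked lactone | c3ccccc3[Se]C[C@H]1C(=O)O[C@@H](C[C@@]2(C)OC(=CC2=O)[C@@H](C)O)[C@@H]1[C@@H]4CO4 | intermediate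
22 | C4 thioacetate: S-acetyl on C4 (4S), C5–C6 oxirane, selenide-masked lactone | c3ccccc3[Se]C[C@H]1C(=O)O[C@@H](C[C@@]2(C)OC(=CC2=O)[C@H](C)SC(C)=O)[C@@H]1[C@@H]4CO4 | intermediate
23 | C4 thiol of 22 (not isolated) | c3ccccc3[Se]C[C@H]1C(=O)O[C@@H](C[C@@]2(C)OC(=CC2=O)[C@H](C)S)[C@@H]1[C@@H]4CO4 | intermediate
24 | macrocyclic hydroxy sulfide: sulfur between C4 (4S) and C5, C6 hydroxyl as in the target, CH2SePh on C11 | c4ccccc4[Se]C[C@H]1C(=O)O[C@H]2C[C@@]3(C)OC(=CC3=O)[C@H](C)SC[C@H](O)[C@H]12 | intermediate
25 | selenoxide of the sulfone derived from 24 (not isolated; selenium centre undefined) | c4ccccc4[Se](=O)C[C@H]1C(=O)O[C@H]2C[C@@]3(C)OC(=CC3=O)[C@H](C)S(=O)(=O)C[C@H](O)[C@H]12 | intermediate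
26 | macrocyclic hydroxy sulfone: SO2 between C4 (4S) and C5, free C6 hydroxyl, α-methylene lactone; C6, C7, C8, C10 as in the target | C=C1C(=O)O[C@H]2C[C@@]3(C)OC(=CC3=O)[C@H](C)S(=O)(=O)C[C@H](O)[C@H]12 | intermediate
27 | C4-chloro derivative of sulfone 26 (not isolated; either C4 epimer) | C=C1C(=O)O[C@H]2C[C@@]3(C)OC(=CC3=O)C(C)(Cl)S(=O)(=O)C[C@H](O)[C@H]12 | intermediate
28 | episulfone: thiirane 1,1-dioxide across C4–C5, cis-fused to the macrocycle (not isolated; C4 and C5 not defined further) | C=C1C(=O)O[C@H]2C[C@@]3(C)OC(=CC3=O)C4(C)C(S4(=O)=O)[C@H](O)[C@H]12 | intermediate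
29 | core alcohol: (4Z)-alkene, free C6 hydroxyl, the target without the epoxyangeloyl group | C=C1C(=O)O[C@H]2C[C@@]3(C)OC(=CC3=O)/C(C)=C\[C@H](O)[C@H]12 | intermediate
30 | angelic acid, (Z)-2-methylbut-2-enoic acid | C/C=C(/C)C(=O)O | starting material
31 | (Z)-2-methylbut-2-en-1-ol | C/C=C(/C)CO | intermediate
32 | [(2R,3S)-2,3-dimethyloxiran-2-yl]methanol | OC[C@@]1(C)O[C@H]1C | intermediate
33 | (2S,3S)-2,3-dimethyloxirane-2-carboxylic acid | OC(=O)[C@@]1(C)O[C@H]1C | intermediate
34 | (2S,3S)-2,3-dimethyloxirane-2-carboxylic 2,4,6-trichlorobenzoic anhydride (not isolated) | O=C(OC(=O)c1c(Cl)cc(Cl)cc1Cl)[C@@]1(C)O[C@H]1C | intermediate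
35 | CNP0258430.4: the (2S,3S)-2,3-dimethyloxirane-2-carboxylate of core alcohol 29 at C6; (4Z,6S,7R,8S,10R) | C=C1C(=O)O[C@H]2C[C@@]3(C)OC(=CC3=O)/C(C)=C\[C@H](OC(=O)[C@@]3(C)O[C@H]3C)[C@H]12 | target

**Step count and risks**

Total step count: 21. Longest linear sequence: 17 steps (steps 1, 2, 4 to 17 and 21, from (R)-citramalic acid).

1. Step 15 (thiacycle closure). What may go wrong: intermolecular epoxide opening (oligomerisation) may outrun the medium-ring closure, or the hindered secondary thiolate may attack the epoxide too slowly. The fallback reverses the polarity of the ring closure (thiolate on C5, activated leaving group on C4). It sets out from mesylate 20 and returns at sulfide 24. HF·pyridine removes only the primary silyl ether to give hydroxy mesylate F1, and K2CO3 in MeOH closes it to epoxide silyl ether F2 with the same inversion at C6. KSAc with AcOH in DMF opens the epoxide at C5 to hydroxy thioacetate F3, and Ac2O in pyridine gives acetate F4. HF·pyridine at rt frees the C4 hydroxyl in alcohol F5, and MsCl/Et3N gives C4 mesylate F6. K2CO3 in degassed MeOH at high dilution then removes both acetyl groups, and the C5 thiolate displaces the activated C4 mesylate with inversion to give 24.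

2. Step 17 (ring contraction). What may go wrong: tert-butoxide or the sulfonyl carbanion may add to the unmasked methylene lactone under the strongly basic conditions. The fallback contracts the ring with the Michael acceptor masked. It sets out from sulfone 26 and returns at core alcohol 29. Me2NH in THF adds to the methylene lactone to give amine adduct F7. The same deprotonation and chlorination should give chloro sulfone F8, and KOtBu should close episulfone F9, which loses SO2 to amino alkene F10. MeI gives methiodide F11, and aqueous NaHCO3 eliminates trimethylamine to return 29.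

3. Step 10 (zinc allylation). What may go wrong: the preference for the chair transition state may be incomplete (a boat or a chelated arrangement through the silyloxy group may compete), which would give a mixture of C6 epimers. The fallback replaces substrate control by reagent control. It sets out from selenide 19, obtained as a mixture with its C6 epimer, and returns at 19. Dess–Martin oxidation of the mixture gives ketone F12. Reduction with BH3·SMe2 and the (S)-Me-CBS oxazaborolidine, with the branched C7 carbon as the large substituent, is expected to return 19 as a single C6 epimer.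

**Further compounds**

F1 | step 15 | hydroxy mesylate: 20 with the primary silyl ether removed | c3ccccc3[Se]C[C@H]1C(=O)O[C@@H](C[C@@]2(C)OC(=CC2=O)[C@@H](C)O[Si](C)(C)C(C)(C)C)[C@@H]1[C@H](OS(C)(=O)=O)CO
F2 | step 15 | epoxide silyl ether: C5–C6 oxirane (C6 as in the target), C4 silyl ether retained | c3ccccc3[Se]C[C@H]1C(=O)O[C@@H](C[C@@]2(C)OC(=CC2=O)[C@@H](C)O[Si](C)(C)C(C)(C)C)[C@@H]1[C@@H]4CO4
F3 | step 15 | hydroxy thioacetate: S-acetyl on C5, free C6 hydroxyl, C4 silyl ether | c3ccccc3[Se]C[C@H]1C(=O)O[C@@H](C[C@@]2(C)OC(=CC2=O)[C@@H](C)O[Si](C)(C)C(C)(C)C)[C@@H]1[C@@H](O)CSC(C)=O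
F4 | step 15 | C6 acetate of F3 | c3ccccc3[Se]C[C@H]1C(=O)O[C@@H](C[C@@]2(C)OC(=CC2=O)[C@@H](C)O[Si](C)(C)C(C)(C)C)[C@@H]1[C@@H](OC(C)=O)CSC(C)=O
F5 | step 15 | C4 alcohol: F4 with the C4 silyl ether removed | c3ccccc3[Se]C[C@H]1C(=O)O[C@@H](C[C@@]2(C)OC(=CC2=O)[C@@H](C)O)[C@@H]1[C@@H](OC(C)=O)CSC(C)=O
F6 | step 15 | C4 methanesulfonate of F5 | c3ccccc3[Se]C[C@H]1C(=O)O[C@@H](C[C@@]2(C)OC(=CC2=O)[C@@H](C)OS(C)(=O)=O)[C@@H]1[C@@H](OC(C)=O)CSC(C)=O
F7 | step 17 | dimethylamine adduct of sulfone 26 (CH2NMe2 on C11, trans to the C7 substituent) | CN(C)C[C@H]1C(=O)O[C@H]2C[C@@]3(C)OC(=CC3=O)[C@H](C)S(=O)(=O)C[C@H](O)[C@H]12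
F8 | step 17 | C4-chloro sulfone of F7 (either C4 epimer) | CN(C)C[C@H]1C(=O)O[C@H]2C[C@@]3(C)OC(=CC3=O)C(C)(Cl)S(=O)(=O)C[C@H](O)[C@H]12
F9 | step 17 | episulfone of the amine-masked series (cis-fused; C4 and C5 not defined further) | CN(C)C[C@H]1C(=O)O[C@H]2C[C@@]3(C)OC(=CC3=O)C4(C)C(S4(=O)=O)[C@H](O)[C@H]12
F10 | step 17 | amino alkene: dimethylamine adduct of core alcohol 29 | CN(C)C[C@H]1C(=O)O[C@H]2C[C@@]3(C)OC(=CC3=O)/C(C)=C\[C@H](O)[C@H]12
F11 | step 17 | trimethylammonium iodide of F10 | C[N+](C)(C)C[C@H]1C(=O)O[C@H]2C[C@@]3(C)OC(=CC3=O)/C(C)=C\[C@H](O)[C@H]12.[I-]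
F12 | step 10 | C6 ketone of selenide 19 | c3ccccc3[Se]C[C@H]1C(=O)O[C@@H](C[C@@]2(C)OC(=CC2=O)[C@@H](C)O[Si](C)(C)C(C)(C)C)[C@@H]1C(=O)CO[Si](C)(C)C(C)(C)C
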